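## Structural features

The target is a flavan. Ring A (the benzo ring, C4a to C8a, hydroxyl on C7) is fused to ring C (O1, C2, C3, C4); ring B (4-hydroxyphenyl, C1'' to C6'') sits on C2; ring D (2,4,6-trihydroxyphenyl, C1' to C6', dodecanoyl on C3') sits on C4. The two stereocentres, C2 (R) and C4 (S), are separated by the C3 methylene and are trans, so in the half-chair of ring C ring B is pseudo-equatorial and ring D pseudo-axial. The C2-O1 bond is a para-hydroxybenzylic ether that can open through a quinone methide and epimerise C2. C4 is a diarylmethine between two electron-rich rings and is open to ionisation and oxidation, and ring D is an acidic, easily oxidised acylphloroglucinol. The difficulty is twofold: two remote benzylic centres must be set 1,3-trans, and five phenolic hydroxyls must be told apart. Once ring C is open, the oxygens on C8a, C2' and C6' all stand five atoms from C2. The key step uses the fact that C2 is the benzylic carbon para to the ring B hydroxyl: loss of the C2 hydrogen and the phenolic proton gives a para-quinone methide with C2 as its methide carbon, and the C8a oxygen can add to it to form O1-C2 and the six-membered ring C. A seco-phenol with every hydroxyl free would offer that methide three oxygen nucleophiles and the oxidase two further para-substituted phenols, so ring D is carried through the ring closure as its triacetate.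

## Logic of the disconnections

15 is traced back to 14 by cutting the three O-acetyl bonds on ring D. The acetates make the preceding ring closure unambiguous: with the C2' and C6' oxygens acylated only the C8a oxygen can reach C2, and ring D is no longer a second para-substituted phenol. Nothing is gained in size. The demand is that unmasking must not open the C2-O1 ether, which calls for methanolysis under a weak base.

14 is opened at O1-C2 to give 12, by way of 13. The cut is made there because C2 is benzylic and para to the ring B hydroxyl, so the bond can be formed by removing the C2 hydrogen and letting the C8a oxygen add. This removes ring C and the C2 stereocentre and leaves an open-chain 1,1,3-triarylpropane with C4 as its only stereocentre. The forward step must dehydrogenate C2-H in preference to the C4 diarylmethine and bring O1 to one face of C2.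

12 goes back to 11 by restoring an acetoxy group on C2 and benzyl groups on the C7, C8a and C4'' oxygens. The C2 oxygen is the trace of the carbonyl through which ring B was attached, and the benzyl ethers carry rings A and B through the organometallic step. One hydrogenolysis must cleave four benzylic C-O bonds without touching the aryl acetates, the ketone or C4, and without letting a transient 4-hydroxybenzylic acetate close ring C on its own.

11 goes back to 10 by removing four acetyl groups. One acetylation serves two ends, masking ring D and activating the C2-O bond for hydrogenolysis; it must reach the chelated hydroxyl next to the ketone.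

10 is cut at C2-C1'' into 7 and 9, the latter made from 8. This takes ring B off as a simple aryl bromide and leaves C2 as a masked aldehyde. The forward addition must prefer the aldehyde over the ring D ketone and tolerate three acidic hydroxyls; the configuration of the new carbinol does not matter.

7 is cut at C4-C1' (and at the hemiacetal C2-O bond) into 3 and 5, by way of 6. The cut follows the innate nucleophilicity of ring D at the carbon between two hydroxyls and creates C4 in a catalytic enantioselective conjugate addition. It divides the skeleton into two achiral halves of similar size. The forward step needs mono-alkylation of 3, 1,4- rather than 1,2-addition, and control of the β-face by the catalyst. The opposite polarity, with ring D as a cinnamaldehyde, was set aside because its β-carbon would lie between two ortho substituents and its ketone would be exposed to the aryl Grignard reagent.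

5 is cut at the C3=C4 double bond to give 4, a two-carbon homologation that must deliver the E enal.

3 is cut at the bond between C3' and the carbonyl carbon into 1 and 2. Because 1 is threefold symmetric the acylation has no regiochemical issue, and the acyl group guards against a second acylation.

## Other disconnections considered

Alternative 1: The cut runs through both O1-C2 and C4-C4a, so ring C would be assembled in one operation from (1R,2R)-1-[4-(benzyloxy)phenyl]-2-[2,4,6-tris(benzyloxy)-3-bromophenyl]cyclopropane A1 and 3-(benzyloxy)phenol A2. In the forward sense, anodic one-electron oxidation of A1 would give an arylcyclopropane radical cation. The hydroxyl of A2 would open it at the ring B carbon with inversion (R in A1 becomes 2R), and after a second electron transfer the ring D benzylic cation would alkylate A2 ortho to the new ether to give the pentabenzyl bromoflavan A3.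

- In its favour: it is convergent, makes two bonds and the ring at once, needs no removal and re-introduction of oxygen at C2, and sets C2 by a stereospecific substitution rather than by an enzyme pocket. On these points it is the better plan on paper.
- Against it: A2 should be oxidised at a potential close to that of A1, so phenol coupling would compete. Radical cations of 1,2-diarylcyclopropanes can reopen and reclose, which would erode the configuration before capture. The positive charge would reside mainly on ring D, so attack at the ring B carbon is not assured. C4 would rest on substrate control, and alkylation para to the hydroxyl of A2 would compete. A1 needs an enantioselective cyclopropanation with a donor-substituted aryl carbene. The lauroyl group would have to enter late, by halogen-metal exchange at a bromide flanked by two benzyloxy groups and acylation with 2.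
- Comparison: structurally it builds more of the target in its key step (two bonds, both centres addressed, against one bond and one centre). Mechanistically both key steps lie outside established practice, so neither is safer. In step count it should be roughly level, since A1 is several steps away and two steps follow A3.

Alternative 2: Ring A is built rather than bought; the cuts are C4a-C5 and C8-C8a. Malonate A4, carrying the complete C4-C3-C2 chain with rings D and B, would add through its malonate carbon to methyl vinyl ketone A5. The new methyl ketone would close by Claisen condensation onto one ester to give dione ester A6. Loss of the ester group, dehydrogenation to the resorcinol, closure of O1-C2 and debenzylation would follow.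

- In its favour: every step is a known reaction type, which is better than the chosen plan. There is no regiochemical question on ring A. Both stereocentres can be set early by well-tried methods (conjugate addition for C4, ketone reduction for C2).
- Against it: the Michael addition would create a quaternary carbon next to the hindered C4 methine. The basic conditions would also enolise the lauroyl ketone. Aromatising a cyclohexane-1,3-dione asks for oxidising or hot conditions in the presence of five benzyl ethers and a benzylic silyl ether. As drawn, the silyloxy centre at C2 of A6 already has the configuration of the target, so an invertive closure (Mitsunobu) would give the C2 epimer; the centre would have to be inverted beforehand, or the closure run by ionisation under substrate control.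
- Comparison: structurally it spends its effort on a ring that is available as a resorcinol unit, and makes and destroys a centre at C4a. Mechanistically it is the safer plan. In step count it should be clearly longer, with at least four steps after A6.

Alternative 3: Ring B is cut at C1''-C6'' and C2''-C3''. Aldehyde A7, with ring C closed and both stereocentres in place, would react with A5 under secondary-amine catalysis: enamine Michael addition, then intramolecular aldol condensation to cyclohexenone A8. Dehydrogenation to the phenol and debenzylation would follow.

- In its favour: only known reaction types are used, again a point on which it is better than the chosen plan. Ring C is closed early, so the selectivity problems of an open seco-phenol do not arise.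
- Against it: in A7 the ring oxygen O1 is β to the aldehyde, so the amine catalyst can open ring C by retro-oxa-Michael reaction and scramble C2. In A8, C1'' is the γ-carbon of the enone, and dienolisation during aromatisation could expel O1 in the same way. The oxidative aromatisation would have to spare the lauroyl chain and the benzyl ethers.
- Comparison: structurally it builds the simplest ring of the target, whereas the chosen plan spends its key step on the ring that carries the stereocentres. Mechanistically each step is safer, but two successive steps threaten C2, which the chosen plan forms last. In step count it needs at least three steps after the key step against one.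

Key step: step 7

Remark on the chemistry: lactol 7 is drawn closed on the ring D hydroxyl para to the ketone; it should equilibrate with the isomer closed on the chelated hydroxyl and with open aldehyde 6, and all three converge in step 4.

Remark on the chemistry: the oxidase of step 7 is assumed to be a flavin-dependent 4-alkylphenol oxidase (eugenol oxidase type) whose substrate pocket has been enlarged by directed evolution.

## Route

Step 1
Reactants: 1 phloroglucinol; 2 lauroyl chloride
Product: 3 1-(2,4,6-trihydroxyphenyl)dodecan-1-one
Conditions: AlCl3 (3.5 equiv), PhNO2, 80 °C; then ice, aq. HCl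
Reagents that add atoms: none
Why: Friedel-Crafts acylation of a symmetric triol whose three free positions are equivalent; the first acyl group deactivates the ring, so the mono-ketone should predominate.

Step 2
Reactants: 4 2,4-bis(benzyloxy)benzaldehyde
Product: 5 (E)-3-[2,4-bis(benzyloxy)phenyl]prop-2-enal
Conditions: Ph3P=CHCHO (1.2 equiv), toluene, 90 °C
Reagents that add atoms: (triphenylphosphoranylidene)acetaldehyde, O=CC=P(c1ccccc1)(c1ccccc1)c1ccccc1
Why: Wittig reaction with a stabilised ylide, which should give the E enal; a small excess of ylide and moderate temperature limit a second homologation.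

Step 3
Reactants: 3 1-(2,4,6-trihydroxyphenyl)dodecan-1-one; 5 (E)-3-[2,4-bis(benzyloxy)phenyl]prop-2-enal
Product: 7 1-[(4S)-4-[2,4-bis(benzyloxy)phenyl]-2,5,7-trihydroxy-3,4-dihydro-2H-chromen-6-yl]dodecan-1-one (lactol; both anomers), via (3S)-3-[2,4-bis(benzyloxy)phenyl]-3-(3-dodecanoyl-2,4,6-trihydroxyphenyl)propanal 6 (not isolated)
Conditions: (S)-2-[diphenyl(trimethylsilyloxy)methyl]pyrrolidine (20 mol %), PhCO2H (20 mol %), 3 (1.5 equiv), toluene-CH2Cl2, 0 °C to rt
Reagents that add atoms: none
Why: Iminium-catalysed Friedel-Crafts alkylation of an electron-rich phenol by an enal with hemiacetalisation; the free ring carbon of 3 should add to the β-carbon of the E iminium ion on the face away from the diphenyl(silyloxy)methyl group, which for the S catalyst gives S at C4. Closure of 6 to the lactol ties up one hydroxyl and so disfavours a second alkylation.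

Step 4
Reactants: 7 lactol from step 3; 8 1-(benzyloxy)-4-bromobenzene
Product: 10 1-[3-[(1S)-1-[2,4-bis(benzyloxy)phenyl]-3-[4-(benzyloxy)phenyl]-3-hydroxypropyl]-2,4,6-trihydroxyphenyl]dodecan-1-one (both carbinol epimers), via [4-(benzyloxy)phenyl]magnesium bromide 9 (not isolated)
Conditions: 8, Mg, THF, reflux; then 7 added to 9 (5 equiv), THF, 0 °C to rt; aq. NH4Cl
Reagents that add atoms: none
Why: Grignard addition to the aldehyde released from the magnesium lactolate; three equivalents of 9 are consumed by the acidic hydroxyls, and the ketone, flanked by two magnesium phenoxides and conjugated with three, should be far less electrophilic than the aldehyde. The carbinol centre is uncontrolled and is removed in step 6.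

Step 5
Reactants: 10 tetraol from step 4
Product: 11 (3S)-3-[2,4-bis(benzyloxy)phenyl]-1-[4-(benzyloxy)phenyl]-3-[2,4,6-tris(acetyloxy)-3-dodecanoylphenyl]propyl acetate (both C1 epimers)
Conditions: Ac2O (8 equiv), pyridine, DMAP (cat.), CH2Cl2, 0 °C to rt
Reagents that add atoms: acetic anhydride, CC(=O)OC(C)=O
Why: Exhaustive O-acetylation under nucleophilic catalysis; it masks the three ring D hydroxyls for the ring closure and turns the C2 hydroxyl into a benzylic acetate that hydrogenolysis can remove.

Step 6
Reactants: 11 tetraacetate from step 5
Product: 12 2-[(1S)-1-(2,4-dihydroxyphenyl)-3-(4-hydroxyphenyl)propyl]-4-dodecanoylbenzene-1,3,5-triyl triacetate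
Conditions: H2 (1 atm), 10% Pd/C, EtOAc, rt
Reagents that add atoms: none
Why: Catalytic hydrogenolysis should cleave the three aryl benzyl ethers and the electron-rich benzylic acetate at C2, while the aryl acetates, the twisted di-ortho-substituted ketone and the C4 centre are left alone.

Step 7
Reactants: 12 seco-phenol triacetate from step 6
Product: 14 2-dodecanoyl-4-[(2R,4S)-7-hydroxy-2-(4-hydroxyphenyl)-3,4-dihydro-2H-chromen-4-yl]benzene-1,3,5-triyl triacetate, via para-quinone methide 13 (not isolated)
Conditions: eugenol oxidase variant (FAD-dependent, pocket enlarged by directed evolution), air, catalase, KH2PO4/K2HPO4 buffer (50 mM, pH 7.5), DMSO (10% v/v), 25 °C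
Reagents that add atoms: none
Why: Proposed new method: the oxidase should bind ring B of 12 as its phenolate and transfer hydride from C2 to the flavin, giving enzyme-bound para-quinone methide 13; the C8a hydroxyl should then add to the methide carbon in place of the water this enzyme family normally delivers, while O2 reoxidises the flavin and leaves H2O2 for catalase. The closest known reaction type is the oxidation of 4-ethylphenol, 4-propylphenol and eugenol by vanillyl alcohol oxidase and eugenol oxidase through the same kind of methide, which water captures to give (R)-1-(4-hydroxyphenyl)alkanols; capture by an internal phenol and a substrate of this size have not been shown. Ring C closes by a 6-exo-trig oxa-conjugate addition of O1 to C2 of the exocyclic methide. The new C2 centre should be set by the face of the methide that the pocket leaves open, the face water takes in the R-selective hydroxylation, and the substrate reinforces it, because the half-chair with ring D pseudo-axial on C4 and the methide ring pseudo-equatorial leads to the 2,4-trans (2R,4S) product. Site selectivity for C2-H over the C4 diarylmethine is secured in 12 because ring B is the only unhindered 4-alkylphenol: ring D is an aryl triacetate that cannot bind as a phenolate, and the position para to the C7 hydroxyl is the tertiary, doubly arylated C4. Selectivity among oxygen nucleophiles is secured because the C2' and C6' oxygens, which would lie as close to C2 as O1, are acetylated, so the C8a hydroxyl is the only phenol within reach. C4 is not touched and keeps its S configuration.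

Step 8
Reactants: 14 flavan triacetate from step 7
Product: 15 1-[2,4,6-trihydroxy-3-[(2R,4S)-7-hydroxy-2-(4-hydroxyphenyl)-3,4-dihydro-2H-chromen-4-yl]phenyl]dodecan-1-one
Conditions: Et3N (5 equiv), MeOH, 0 °C to rt, argon
Reagents that add atoms: none
Why: Amine-promoted methanolysis of aryl acetates that are activated by the ortho and para acyl group; the conditions should be too mild to open the C2-O1 ether through the ring B phenoxide, so C2 and C4 are kept.

## Compound list

1 | phloroglucinol (benzene-1,3,5-triol) | Oc1cc(O)cc(O)c1 | starting material
2 | lauroyl chloride (dodecanoyl chloride) | CCCCCCCCCCCC(Cl)=O | starting material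
3 | 1-(2,4,6-trihydroxyphenyl)dodecan-1-one | CCCCCCCCCCCC(=O)c1c(O)cc(O)cc1O | intermediate
4 | 2,4-bis(benzyloxy)benzaldehyde | O=Cc1ccc(OCc2ccccc2)cc1OCc1ccccc1 | starting material
5 | (E)-3-[2,4-bis(benzyloxy)phenyl]prop-2-enal | O=C/C=C/c1ccc(OCc2ccccc2)cc1OCc1ccccc1 | intermediate
6 | (3S)-3-[2,4-bis(benzyloxy)phenyl]-3-(3-dodecanoyl-2,4,6-trihydroxyphenyl)propanal | CCCCCCCCCCCC(=O)c1c(O)cc(O)c([C@@H](CC=O)c2ccc(OCc3ccccc3)cc2OCc2ccccc2)c1O | intermediate (not isolated)
7 | 1-[(4S)-4-[2,4-bis(benzyloxy)phenyl]-2,5,7-trihydroxy-3,4-dihydro-2H-chromen-6-yl]dodecan-1-one (lactol, both anomers) | CCCCCCCCCCCC(=O)c1c(O)cc2OC(O)C[C@@H](c3ccc(OCc4ccccc4)cc3OCc3ccccc3)c2c1O | intermediate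
8 | 1-(benzyloxy)-4-bromobenzene | Brc1ccc(OCc2ccccc2)cc1 | starting material
9 | [4-(benzyloxy)phenyl]magnesium bromide | Br[Mg]c1ccc(OCc2ccccc2)cc1 | intermediate (not isolated)
10 | 1-[3-[(1S)-1-[2,4-bis(benzyloxy)phenyl]-3-[4-(benzyloxy)phenyl]-3-hydroxypropyl]-2,4,6-trihydroxyphenyl]dodecan-1-one (both carbinol epimers) | CCCCCCCCCCCC(=O)c1c(O)cc(O)c([C@@H](CC(O)c2ccc(OCc3ccccc3)cc2)c2ccc(OCc3ccccc3)cc2OCc2ccccc2)c1O | intermediate
11 | (3S)-3-[2,4-bis(benzyloxy)phenyl]-1-[4-(benzyloxy)phenyl]-3-[2,4,6-tris(acetyloxy)-3-dodecanoylphenyl]propyl acetate (both C1 epimers) | CCCCCCCCCCCC(=O)c1c(OC(C)=O)cc(OC(C)=O)c([C@@H](CC(OC(C)=O)c2ccc(OCc3ccccc3)cc2)c2ccc(OCc3ccccc3)cc2OCc2ccccc2)c1OC(C)=O | intermediate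
12 | 2-[(1S)-1-(2,4-dihydroxyphenyl)-3-(4-hydroxyphenyl)propyl]-4-dodecanoylbenzene-1,3,5-triyl triacetate (seco-phenol, key-step precursor) | CCCCCCCCCCCC(=O)c1c(OC(C)=O)cc(OC(C)=O)c([C@@H](CCc2ccc(O)cc2)c2ccc(O)cc2O)c1OC(C)=O | intermediate
13 | 2-[(1S)-1-(2,4-dihydroxyphenyl)-3-(4-oxocyclohexa-2,5-dien-1-ylidene)propyl]-4-dodecanoylbenzene-1,3,5-triyl triacetate (para-quinone methide) | CCCCCCCCCCCC(=O)c1c(OC(C)=O)cc(OC(C)=O)c([C@@H](CC=C2C=CC(=O)C=C2)c2ccc(O)cc2O)c1OC(C)=O | intermediate (not isolated)
14 | 2-dodecanoyl-4-[(2R,4S)-7-hydroxy-2-(4-hydroxyphenyl)-3,4-dihydro-2H-chromen-4-yl]benzene-1,3,5-triyl triacetate (key-step product) | CCCCCCCCCCCC(=O)c1c(OC(C)=O)cc(OC(C)=O)c([C@H]2C[C@H](c3ccc(O)cc3)Oc3cc(O)ccc32)c1OC(C)=O | intermediate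
15 | 1-[2,4,6-trihydroxy-3-[(2R,4S)-7-hydroxy-2-(4-hydroxyphenyl)-3,4-dihydro-2H-chromen-4-yl]phenyl]dodecan-1-one | CCCCCCCCCCCC(=O)c1c(O)cc(O)c([C@H]2C[C@H](c3ccc(O)cc3)Oc3cc(O)ccc32)c1O | target

## Step count and least certain steps

Total step count: 8. Longest linear sequence: 7 steps (4 to 5 to 7 to 10 to 11 to 12 to 14 to 15; the branch from 1 through 3 is equally long).

**Step 7 (key step, new method).**
- What may go wrong: the large, lipophilic substrate may not bind productively, so no turnover occurs. Water may capture the methide to give the C2 carbinol, or the methide may tautomerise to the C2=C3 styrene. The product, still a 4-substituted phenol with a benzylic C2-H, may be oxidised further with opening of ring C. Slow acetyl transfer from ring D to the C8a oxygen or hydrolysis in the buffer would re-expose the competing ring D oxygens. Oxidation from ring A at C4 would erase that centre.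
- Fallback (known chemistry, from 3, rejoining at 15): the C4-C1' bond is made last on a ring C that is already closed. 7-Hydroxy-4H-chromen-4-one would be benzylated (BnBr, K2CO3, DMF) to 7-(benzyloxy)-4H-chromen-4-one F1. Conjugate addition of 4-(benzyloxy)phenylboronic acid to F1 under Pd(OCOCF3)2 and a chiral tert-butyl pyridine-oxazoline ligand (the enantiomer that delivers 2R) should give (2R)-7-(benzyloxy)-2-[4-(benzyloxy)phenyl]-2,3-dihydro-4H-chromen-4-one F2. NaBH4 in MeOH-THF should reduce it to (2R)-7-(benzyloxy)-2-[4-(benzyloxy)phenyl]-3,4-dihydro-2H-chromen-4-ol F3 (C4 epimers, both usable). Ionisation of F3 at C4 with BF3·OEt2 in the presence of excess 3 (dioxane-CH2Cl2, 0 °C) should give the Friedel-Crafts product 1-[3-[(2R,4S)-7-(benzyloxy)-2-[4-(benzyloxy)phenyl]-3,4-dihydro-2H-chromen-4-yl]-2,4,6-trihydroxyphenyl]dodecan-1-one F4. The arene should enter anti to ring B, and the 2,4-cis isomer would be removed by chromatography. Hydrogenolysis (H2, 10% Pd/C, EtOAc) of the two benzyl ethers then gives 15.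

**Step 3.**
- What may go wrong: the iminium ion of the doubly alkoxylated enal is weakly electrophilic, so the addition may stall. A second alkylation at the remaining free carbon of ring D, or 1,2-addition and condensation to a 2H-chromene, may compete. A slow reaction leaves room for loss of enantioselectivity.
- Fallback (from 3 and 5, rejoining at 7): the enal is activated as an α,β-unsaturated acyl azolium instead of an iminium ion. A chiral aminoindanol-derived triazolium carbene precatalyst with base and 3,3',5,5'-tetra-tert-butyldiphenoquinone as oxidant should annulate 5 with 3 to (4S)-4-[2,4-bis(benzyloxy)phenyl]-6-dodecanoyl-5,7-dihydroxy-3,4-dihydro-2H-chromen-2-one F5. i-Bu2AlH (excess to cover the two phenols, CH2Cl2, -78 °C) should reduce the aryl lactone, which is far more electrophilic than the phenoxide-flanked ketone, to lactol 7.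

**Step 4.**
- What may go wrong: the polymagnesium phenoxide may precipitate and stop the addition. The aldehyde may be enolised by the basic reagent. At higher temperature the reagent may begin to attack the ketone.
- Fallback (from 7, rejoining directly at 10): rhodium-catalysed 1,2-addition of 4-(benzyloxy)phenylboronic acid to the aldehyde form of 7 (Rh(acac)(CO)2, 1,1'-bis(diphenylphosphino)ferrocene, DME-H2O, 80 °C). This tolerates free phenols and should not touch the hindered ketone. It makes no new compound.

**Step 6.**
- What may go wrong: once the ring B benzyl ether is cleaved, the 4-hydroxybenzylic acetate can lose acetic acid to give methide 13 without the enzyme. The freed C8a hydroxyl would then close ring C under substrate control only, giving C2 epimers. Acetyl transfer from ring D to the new phenols may also begin.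
- Fallback (from 11, rejoining at 12): the two reductions are separated. Ionic hydrogenation of the benzylic acetate (Et3SiH, BF3·OEt2, CH2Cl2, -40 °C), while every phenol is still capped, should give 2-[(1S)-1-[2,4-bis(benzyloxy)phenyl]-3-[4-(benzyloxy)phenyl]propyl]-4-dodecanoylbenzene-1,3,5-triyl triacetate F6. Hydrogenolysis of its three benzyl ethers (H2, 10% Pd/C, EtOAc) then gives 12 with no ionisable group left on C2.

## Further compounds

F1 | step 7 | 7-(benzyloxy)-4H-chromen-4-one | O=c1ccoc2cc(OCc3ccccc3)ccc12
F2 | step 7 | (2R)-7-(benzyloxy)-2-[4-(benzyloxy)phenyl]-2,3-dihydro-4H-chromen-4-one | O=C1C[C@H](c2ccc(OCc3ccccc3)cc2)Oc2cc(OCc3ccccc3)ccc12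
F3 | step 7 | (2R)-7-(benzyloxy)-2-[4-(benzyloxy)phenyl]-3,4-dihydro-2H-chromen-4-ol (C4 epimers) | OC1C[C@H](c2ccc(OCc3ccccc3)cc2)Oc2cc(OCc3ccccc3)ccc12
F4 | step 7 | 1-[3-[(2R,4S)-7-(benzyloxy)-2-[4-(benzyloxy)phenyl]-3,4-dihydro-2H-chromen-4-yl]-2,4,6-trihydroxyphenyl]dodecan-1-one | CCCCCCCCCCCC(=O)c1c(O)cc(O)c([C@H]2C[C@H](c3ccc(OCc4ccccc4)cc3)Oc3cc(OCc4ccccc4)ccc32)c1O
F5 | step 3 | (4S)-4-[2,4-bis(benzyloxy)phenyl]-6-dodecanoyl-5,7-dihydroxy-3,4-dihydro-2H-chromen-2-one | CCCCCCCCCCCC(=O)c1c(O)cc2OC(=O)C[C@@H](c3ccc(OCc4ccccc4)cc3OCc3ccccc3)c2c1O
F0 | step 4 | none | none
F6 | step 6 | 2-[(1S)-1-[2,4-bis(benzyloxy)phenyl]-3-[4-(benzyloxy)phenyl]propyl]-4-dodecanoylbenzene-1,3,5-triyl triacetate | CCCCCCCCCCCC(=O)c1c(OC(C)=O)cc(OC(C)=O)c([C@@H](CCc2ccc(OCc3ccccc3)cc2)c2ccc(OCc3ccccc3)cc2OCc2ccccc2)c1OC(C)=O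
A1 | alternative 1 | (1R,2R)-1-[4-(benzyloxy)phenyl]-2-[2,4,6-tris(benzyloxy)-3-bromophenyl]cyclopropane | Brc1c(OCc2ccccc2)cc(OCc2ccccc2)c([C@@H]2C[C@H]2c2ccc(OCc3ccccc3)cc2)c1OCc1ccccc1
A2 | alternative 1 | 3-(benzyloxy)phenol | Oc1cccc(OCc2ccccc2)c1
A3 | alternative 1 | (2R,4S)-7-(benzyloxy)-2-[4-(benzyloxy)phenyl]-4-[2,4,6-tris(benzyloxy)-3-bromophenyl]-3,4-dihydro-2H-chromene | Brc1c(OCc4ccccc4)cc(OCc4ccccc4)c([C@H]2C[C@H](c3ccc(OCc4ccccc4)cc3)Oc3cc(OCc4ccccc4)ccc32)c1OCc1ccccc1
A4 | alternative 2 | dimethyl 2-[(1S,3R)-3-[4-(benzyloxy)phenyl]-3-[(tert-butyldimethylsilyl)oxy]-1-[2,4,6-tris(benzyloxy)-3-dodecanoylphenyl]propyl]malonate | CCCCCCCCCCCC(=O)c1c(OCc4ccccc4)cc(OCc4ccccc4)c([C@@H](C[C@H](c3ccc(OCc4ccccc4)cc3)O[Si](C)(C)C(C)(C)C)C(C(=O)OC)C(=O)OC)c1OCc1ccccc1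
A5 | alternative 2 | methyl vinyl ketone (but-3-en-2-one) | CC(=O)C=C
A6 | alternative 2 | methyl 1-[(1R,3R)-3-[4-(benzyloxy)phenyl]-3-[(tert-butyldimethylsilyl)oxy]-1-[2,4,6-tris(benzyloxy)-3-dodecanoylphenyl]propyl]-2,4-dioxocyclohexane-1-carboxylate (C1 epimers) | CCCCCCCCCCCC(=O)c1c(OCc4ccccc4)cc(OCc4ccccc4)c([C@@H](C[C@H](c3ccc(OCc4ccccc4)cc3)O[Si](C)(C)C(C)(C)C)C3(C(=O)OC)CCC(=O)CC3=O)c1OCc1ccccc1
A7 | alternative 3 | 2-[(2R,4S)-7-(benzyloxy)-4-[2,4,6-tris(benzyloxy)-3-dodecanoylphenyl]-3,4-dihydro-2H-chromen-2-yl]acetaldehyde | CCCCCCCCCCCC(=O)c1c(OCc4ccccc4)cc(OCc4ccccc4)c([C@H]2C[C@H](CC=O)Oc3cc(OCc4ccccc4)ccc32)c1OCc1ccccc1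
A8 | alternative 3 | 4-[(2R,4S)-7-(benzyloxy)-4-[2,4,6-tris(benzyloxy)-3-dodecanoylphenyl]-3,4-dihydro-2H-chromen-2-yl]cyclohex-2-en-1-one (C1'' epimers) | CCCCCCCCCCCC(=O)c1c(OCc4ccccc4)cc(OCc4ccccc4)c([C@H]2C[C@H](C3C=CC(=O)CC3)Oc3cc(OCc4ccccc4)ccc32)c1OCc1ccccc1
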